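Readings and results were generated by integration with made-up constants; noise was put on by code.

Equal amounts stand in these flasks, 0.16 M of starting material against 0.160 M of second substrate. The candidate steps take one of each per target, so the ceiling is the whole charge, and the question is how fast it is approached.

common to all: starting material 0.16 M

| run | second substrate | free enzyme | remark | time |
|---|---|---|---|---|
| delta | 0.16 M | 0.77 µM | run made earlier |  |
| gamma | 0.16 M | 5.6 µM | run made earlier |  |
| Saturday's | 0.160 M | 2.0 µM |  | 10 min |
| Wednesday's | 0.160 M | 1.5 µM |  | 10 min |
| Friday's | 0.160 M | 5.0 µM |  | 10 min |
| Monday's | 0.160 M | 0.60 µM |  | 10 min |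
| Thursday's | 0.160 M | 2.7 µM |  | 10 min |

- delta (time / min: target / %): 0.500: 1.2; 1.50: 3.0; 3.00: 6.0; 4.00: 6.7; 6.00: 10.8; 8.00: 11.9; 10.0: 16.0
- gamma (time / min: target / %): 1.33: 14.6; 3.00: 33.9; 4.00: 43.4; 6.00: 61.4; 8.00: 73.8; 10.0: 81.8

(standard deviation of a reading: 1 percentage point)

- the flasks put in order of amount of target, in percent of the starting material charged, best first, at 10 min (Saturday's / Wednesday's / Friday's / Monday's / Thursday's)
- the amount of target, in percent of the starting material charged of the flask you put first, at 10 min
- the amount of target, in percent of the starting material charged of the flask you put last, at 10 min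

- what was read earlier has a scatter of 1 percentage point, one standard deviation
- candidate steps: starting material + free enzyme <-> first complex; free enzyme -> spent catalyst; second complex -> free enzyme + target; first complex -> loaded enzyme + first product; second substrate + loaded enzyme <-> second complex

Friday's has 50.0 µM·min of enzyme dose, the charge of free enzyme times the time. If the enzyme survives and rate follows its charge, flasks with equal substrate charges stand at equal conversion at equal dose (Selwyn's test). We test this first. The delta run reaches 7.70 µM·min at its last reading and stands at 16.0%. The gamma run reaches that dose at 1.38 min, where its readings give 15.1%. That is a gap of 0.90 percentage points against a scatter of 1 point, so the two runs share one curve.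

Monday's has a dose of 6.00 µM·min. We reach it in two ways. The delta run passes it at 7.79 min, which gives 11.8%. Gamma's first reading, scaled by dose, gives 11.8%. These come from different runs, but each hangs on few readings with a scatter of 1 point, so their agreement may be chance. Delta's reading at 8.00 min lies below the line between its neighbours, and that line gives 13.1% for Monday's. So we hold Monday's between 11.8% and 13.1%.

For Friday's the same two ways part. The scaled line gives 98.0%, but the gamma curve at 8.93 min gives 77.5%. The line cheats: gamma's last 2.00 min add 8 points, a slower gain than the 14.6% of its first 1.33 min. We keep the curve. At one time the doses stand as the charges, so Friday's comes first and Monday's last.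

The forecast reads Friday's > Thursday's > Saturday's > Wednesday's > Monday's, with 77.5% and 12.3%, on the ground “The order simply follows enzyme loading.”; its top matches ours and its low lies between our 11.8% and 13.1%.

    starting material + free enzyme ⇌ first complex (K = 1.80 L mol⁻¹, k = 14000 L mol⁻¹ s⁻¹)
    free enzyme → spent catalyst (k = 5.60 × 10⁻⁶ s⁻¹)
    second complex → free enzyme + target (k = 120 s⁻¹)
    first complex → loaded enzyme + first product (k = 5600 s⁻¹)
    second substrate + loaded enzyme ⇌ second complex (K = 7.60 L mol⁻¹, k = 60000 L mol⁻¹ s⁻¹)

The flasks give Friday's > Thursday's > Saturday's > Wednesday's > Monday's: Friday's, at 50.0 µM·min, reaches 77.9%, and Monday's reaches 13.1%, 1.3 points above our lower figure. In Friday's at 3.88 min, starting material has a half-life of 2.0 min by the forward step into first complex, and second substrate one of 0.073 min by its forward step. Yet Friday's second complex falls back 66 times faster than it goes on, and its spent catalyst at 10.0 min is 0.0289% of the catalyst charged. Monday's, left to 100 min, has a dose of 60.0 µM·min, beyond gamma's last 56.0 µM·min at 81.8%, and stands at 85.0%.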